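**Plan**

1. Target numbering: O1, C2 (bearing syringyl ring B), C3 (bearing C9H2OH), ring A = C3a to C7a, acetyl on C5, methoxy on C7.
2. Enabling feature: C3 carries C9, a carbon that can stand at the carboxyl level, next to aryl carbon C3a. The dihydrofuran is therefore a contracted chroman-4-one ring, in which C9 was the C4 carbonyl and C3–C3a is made by a 1,2-shift of C3a from C4 to C3.
3. Cuts, in retrosynthetic order: O–benzyl and C5–acetyl (back to C5–Br); C9–OH back to the methyl ester; C3–C3a (back to the (2S)-chromanone); C2–ring B (conjugate addition to a chromone); chromone C2 from an amide acetal.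
4. Forward: ring A is bought, the pyranone is closed on it, ring B is joined at C2, and the six-membered ring is contracted to the dihydrofuran. Ester reduction, acetyl installation and debenzylation follow.
5. Stereochemistry: C2 (S) comes from a PyOx–palladium catalysed conjugate addition; C3 (trans to C2) comes from the substrate-controlled ring contraction.

Key step: step 6

Assumption: (R)-t-BuPyOx is taken to deliver the (2S)-chromanone, by analogy with the sense in which the (S)-ligand adds aryl groups to cyclic enones; should the addition favour the (2R)-series, the antipodal ligand is used and nothing else changes.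

**Route**

Step 1
Reactants: 1 4-bromo-2,6-dimethoxyphenol
Product: 2 2-(benzyloxy)-5-bromo-1,3-dimethoxybenzene
Conditions: BnBr, K2CO3, DMF, 60 °C
Reagents that add atoms: benzyl bromide, BrCc1ccccc1
Why: Williamson ether synthesis on the phenoxide; the benzyl ether should withstand the organolithium, the acidic oxidative step 6 and the hydride, and can be removed with BCl3 at the end.

Step 2
Reactants: 2 2-(benzyloxy)-5-bromo-1,3-dimethoxybenzene
Product: 5 [4-(benzyloxy)-3,5-dimethoxyphenyl]boronic acid, via aryllithium 3 (not isolated), via lithium aryl(triisopropoxy)borate 4 (not isolated)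
Conditions: n-BuLi, THF, −78 °C; B(OiPr)3, −78 °C to rt; 1 M HCl
Reagents that add atoms: triisopropyl borate, CC(C)OB(OC(C)C)OC(C)C; water, O
Why: Bromine–lithium exchange at −78 °C is faster than ortho-lithiation or attack on the benzyl ether, and borylation of the aryllithium followed by acidic hydrolysis of the ate complex is the standard route to an arylboronic acid.

Step 3
Reactants: 6 1-(5-bromo-2-hydroxy-3-methoxyphenyl)ethanone; 7 N,N-dimethylformamide dimethyl acetal
Product: 8 (2E)-1-(5-bromo-2-hydroxy-3-methoxyphenyl)-3-(dimethylamino)prop-2-en-1-one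
Conditions: toluene, 100 °C
Reagents that add atoms: none
Why: Enaminone formation by condensation of the methyl ketone with the amide acetal, with loss of two molecules of methanol, should leave the chelated phenol free and give the E isomer.

Step 4
Reactants: 8 (2E)-1-(5-bromo-2-hydroxy-3-methoxyphenyl)-3-(dimethylamino)prop-2-en-1-one
Product: 9 6-bromo-8-methoxy-4H-chromen-4-one
Conditions: conc. HCl, CH2Cl2, reflux
Reagents that add atoms: none
Why: Acid-promoted addition of the phenol to the protonated enaminone and elimination of dimethylamine (addition–elimination cyclisation) closes the pyranone ring to the chromone.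

Step 5
Reactants: 9 6-bromo-8-methoxy-4H-chromen-4-one; 5 [4-(benzyloxy)-3,5-dimethoxyphenyl]boronic acid
Product: 10 (2S)-2-[4-(benzyloxy)-3,5-dimethoxyphenyl]-6-bromo-8-methoxy-2,3-dihydro-4H-chromen-4-one
Conditions: Pd(OCOCF3)2 (5 mol %), (R)-t-BuPyOx (6 mol %), NH4PF6 (30 mol %), H2O (5 equiv), ClCH2CH2Cl, 60 °C
Reagents that add atoms: none
Why: Palladium-catalysed asymmetric conjugate addition of an arylboronic acid, in which transmetalation to the cationic divalent palladium–PyOx complex, enantioface-selective insertion of the chromone C2=C3 bond and protonolysis of the palladium enolate set C2 (S) under ligand control, while the metal stays divalent and should leave the C–Br bond alone.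

Step 6
Reactants: 10 (2S)-2-[4-(benzyloxy)-3,5-dimethoxyphenyl]-6-bromo-8-methoxy-2,3-dihydro-4H-chromen-4-one
Product: 13 methyl (2S,3S)-2-[4-(benzyloxy)-3,5-dimethoxyphenyl]-5-bromo-7-methoxy-2,3-dihydro-1-benzofuran-3-carboxylate, via enol ether 11 (not isolated), via trans-3-iodanyl ketal 12 (not isolated)
Conditions: PhI(OAc)2 (1.2 equiv), conc. H2SO4 (1 equiv), HC(OMe)3, 0 °C to rt
Reagents that add atoms: trimethyl orthoformate, COC(OC)OC
Why: Acid and the orthoformate turn the C4 ketone into enol ether 11, the trivalent iodine electrophile adds to C3 on the face opposite the equatorial C2 aryl group and methanol capture at C4 gives ketal 12, whose equatorial C3–I bond is antiperiplanar to the C4–C4a ring bond; ring A carbon C4a (C3a of the product) then bridges to C3 as a phenonium ion and shifts from C4 to C3 with inversion as iodobenzene leaves, and the dimethoxycarbenium ion left at the old C4 is demethylated to the methyl ester. This is the known oxidative ring contraction of flavanones by trivalent iodine or thallium trinitrate in acidic trimethyl orthoformate, a 1,2-aryl shift of the same family as the rearrangement of aryl alkyl ketones to arylalkanoates. The dihydrofuran ring is not closed end to end but arises by contraction of the pyranone, formally a 3-exo-tet attack of C4a on C3 followed by cleavage of C4–C4a, with the O1–C2 bond untouched. C2 (S) is carried over from 10 and controls C3 (S, trans), kinetically through anti iodination and invertive migration and thermodynamically because trans is the less crowded arrangement at the epimerisable ester carbon. The step needs ring A to migrate in preference to the C2 aryl group or to elimination giving the flavone, and it needs ring B to escape oxidation: the equatorial leaving group and the O1 atom ortho to C4a should secure the first, the 4-benzyloxy group twisted out of conjugation by its two flanking methoxy groups makes ring B a poor migrating group and harder to oxidise, and a bromine is carried at the future acetyl position because a second aryl methyl ketone would rearrange in the same way.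

Step 7
Reactants: 13 methyl (2S,3S)-2-[4-(benzyloxy)-3,5-dimethoxyphenyl]-5-bromo-7-methoxy-2,3-dihydro-1-benzofuran-3-carboxylate
Product: 14 [(2S,3R)-2-[4-(benzyloxy)-3,5-dimethoxyphenyl]-5-bromo-7-methoxy-2,3-dihydro-1-benzofuran-3-yl]methanol
Conditions: LiBH4, THF, 0 °C to rt; then H2O
Reagents that add atoms: none
Why: Chemoselective ester reduction by LiBH4 should give the C9 primary alcohol without touching the aryl bromide or the benzyl ether, and the trans C3 centre is not inverted (its descriptor changes from S to R only because the substituent priorities change).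

Step 8
Reactants: 14 [(2S,3R)-2-[4-(benzyloxy)-3,5-dimethoxyphenyl]-5-bromo-7-methoxy-2,3-dihydro-1-benzofuran-3-yl]methanol
Product: 16 1-[(2S,3R)-2-[4-(benzyloxy)-3,5-dimethoxyphenyl]-3-(hydroxymethyl)-7-methoxy-2,3-dihydro-1-benzofuran-5-yl]ethan-1-one, via enol ether 15 (not isolated)
Conditions: tributyl(1-ethoxyvinyl)stannane, Pd(PPh3)4 (5 mol %), toluene, 100 °C; then 1 M HCl, THF, rt
Reagents that add atoms: tributyl(1-ethoxyvinyl)stannane, CCCC[Sn](CCCC)(CCCC)C(=C)OCC; water, O
Why: Stille coupling, in which zerovalent palladium inserts into the only C–Br bond and the 1-ethoxyvinyl group is transferred from tin, followed by mild acid hydrolysis of the enol ether to the methyl ketone, with the free alcohol and both stereocentres as spectators.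

Step 9
Reactants: 16 1-[(2S,3R)-2-[4-(benzyloxy)-3,5-dimethoxyphenyl]-3-(hydroxymethyl)-7-methoxy-2,3-dihydro-1-benzofuran-5-yl]ethan-1-one
Product: 17 1-[(2S,3R)-2-(4-hydroxy-3,5-dimethoxyphenyl)-3-(hydroxymethyl)-7-methoxy-2,3-dihydro-1-benzofuran-5-yl]ethan-1-one
Conditions: BCl3 (3 equiv), pentamethylbenzene (3 equiv), CH2Cl2, −78 °C; then H2O
Reagents that add atoms: none
Why: Lewis-acid cleavage of the aryl benzyl ether by BCl3 at −78 °C, with pentamethylbenzene trapping the benzyl cation (Friedel–Crafts benzylation), should free the phenol, since the benzyl ether flanked by two methoxy groups is the most labile ether present and the ketone, the methyl ethers and the stereocentres are not expected to react at this temperature.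

**Compound list**

1 | 4-bromo-2,6-dimethoxyphenol | COc1cc(Br)cc(OC)c1O | starting material
2 | 2-(benzyloxy)-5-bromo-1,3-dimethoxybenzene | COc1cc(Br)cc(OC)c1OCc1ccccc1 | intermediate
3 | [4-(benzyloxy)-3,5-dimethoxyphenyl]lithium | [Li]c1cc(OC)c(OCc2ccccc2)c(OC)c1 | intermediate
4 | lithium [4-(benzyloxy)-3,5-dimethoxyphenyl]tri(propan-2-yloxy)borate | [Li+].CC(C)O[B-](OC(C)C)(OC(C)C)c1cc(OC)c(OCc2ccccc2)c(OC)c1 | intermediate
5 | [4-(benzyloxy)-3,5-dimethoxyphenyl]boronic acid | COc1cc(B(O)O)cc(OC)c1OCc1ccccc1 | intermediate
6 | 1-(5-bromo-2-hydroxy-3-methoxyphenyl)ethanone | CC(=O)c1cc(Br)cc(OC)c1O | starting material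
7 | N,N-dimethylformamide dimethyl acetal | COC(OC)N(C)C | starting material
8 | (2E)-1-(5-bromo-2-hydroxy-3-methoxyphenyl)-3-(dimethylamino)prop-2-en-1-one | CN(C)/C=C/C(=O)c1cc(Br)cc(OC)c1O | intermediate
9 | 6-bromo-8-methoxy-4H-chromen-4-one | COc1cc(Br)cc2c(=O)ccoc12 | intermediate
10 | (2S)-2-[4-(benzyloxy)-3,5-dimethoxyphenyl]-6-bromo-8-methoxy-2,3-dihydro-4H-chromen-4-one | COc1cc([C@@H]2CC(=O)c3cc(Br)cc(OC)c3O2)cc(OC)c1OCc1ccccc1 | intermediate
11 | (2S)-2-[4-(benzyloxy)-3,5-dimethoxyphenyl]-6-bromo-4,8-dimethoxy-2H-chromene | COc1cc([C@@H]2C=C(OC)c3cc(Br)cc(OC)c3O2)cc(OC)c1OCc1ccccc1 | intermediate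
12 | trans-(2R,3R)-3-[acetoxy(phenyl)-λ3-iodanyl]-2-[4-(benzyloxy)-3,5-dimethoxyphenyl]-6-bromo-4,4,8-trimethoxy-3,4-dihydro-2H-chromene (C2 spatially unchanged; its descriptor changes because C3 now outranks the aryl group) | COc1cc([C@@H]2[C@@H]([I](OC(C)=O)c4ccccc4)C(OC)(OC)c3cc(Br)cc(OC)c3O2)cc(OC)c1OCc1ccccc1 | intermediate
13 | methyl (2S,3S)-2-[4-(benzyloxy)-3,5-dimethoxyphenyl]-5-bromo-7-methoxy-2,3-dihydro-1-benzofuran-3-carboxylate (trans) | COc1cc([C@H]2Oc3c(OC)cc(Br)cc3[C@@H]2C(=O)OC)cc(OC)c1OCc1ccccc1 | intermediate
14 | [(2S,3R)-2-[4-(benzyloxy)-3,5-dimethoxyphenyl]-5-bromo-7-methoxy-2,3-dihydro-1-benzofuran-3-yl]methanol | COc1cc([C@H]2Oc3c(OC)cc(Br)cc3[C@@H]2CO)cc(OC)c1OCc1ccccc1 | intermediate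
15 | [(2S,3R)-2-[4-(benzyloxy)-3,5-dimethoxyphenyl]-5-(1-ethoxyethenyl)-7-methoxy-2,3-dihydro-1-benzofuran-3-yl]methanol | COc1cc([C@H]2Oc3c(OC)cc(C(=C)OCC)cc3[C@@H]2CO)cc(OC)c1OCc1ccccc1 | intermediate
16 | 1-[(2S,3R)-2-[4-(benzyloxy)-3,5-dimethoxyphenyl]-3-(hydroxymethyl)-7-methoxy-2,3-dihydro-1-benzofuran-5-yl]ethan-1-one | COc1cc([C@H]2Oc3c(OC)cc(C(C)=O)cc3[C@@H]2CO)cc(OC)c1OCc1ccccc1 | intermediate
17 | 1-[(2S,3R)-2-(4-hydroxy-3,5-dimethoxyphenyl)-3-(hydroxymethyl)-7-methoxy-2,3-dihydro-1-benzofuran-5-yl]ethan-1-one (CNP0167808.1) | COc1cc([C@H]2Oc3c(OC)cc(C(C)=O)cc3[C@@H]2CO)cc(OC)c1O | target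

**Step count**

Total: 9 steps. Longest linear sequence: 7 steps (steps 3 to 9 from ketone 6; equally steps 1, 2 and 5 to 9 from phenol 1).

**Steps most likely to fail**

Step 6. The trivalent iodine reagent may oxidise the alkoxy-substituted rings. The C2 aryl group may migrate instead of ring A, or elimination to the flavone may compete. The strong acid may also ionise the benzylic C2–O1 bond and erode the C2 configuration.

Step 5. Transmetalation of the electron-rich boronic acid may be slow and lose to protodeboronation. Enantioface discrimination on the 8-methoxychromone may be insufficient. Catalyst reduction to zerovalent palladium would also engage the aryl bromide. The fallback gives up catalytic asymmetric induction for a racemic synthesis with resolution, and sets out from bromide 2 and ketone 6. Bromine–lithium exchange of 2 (through 3) and a DMF quench give 4-(benzyloxy)-3,5-dimethoxybenzaldehyde F1. Claisen–Schmidt condensation of F1 with 6 (KOH, EtOH, rt) gives the chalcone (2E)-3-[4-(benzyloxy)-3,5-dimethoxyphenyl]-1-(5-bromo-2-hydroxy-3-methoxyphenyl)prop-2-en-1-one F2. NaOAc in refluxing EtOH closes it by oxa-Michael addition to racemic 2-[4-(benzyloxy)-3,5-dimethoxyphenyl]-6-bromo-8-methoxy-2,3-dihydro-4H-chromen-4-one F3. Preparative HPLC on a polysaccharide chiral stationary phase separates the enantiomers, and the (2S)-enantiomer re-enters the route as 10.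

Step 9. BCl3 may ionise the benzylic C2–O1 bond once the para phenol is unmasked, leading to epimerisation at C2 or ring opening, and it may also cleave a methyl ether. The fallback replaces Lewis-acid ionisation by reductive cleavage and sets out from ketone 16. Hydrogenolysis with H2 (1 atm) over Pd/C in EtOAc at rt, stopped after one equivalent of uptake so that the aryl ketone is not reduced, removes the benzyl group as toluene without any cationic intermediate and arrives directly at target 17. No new compound is made.

**Further compounds**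

F1 | step 5 | 4-(benzyloxy)-3,5-dimethoxybenzaldehyde | COc1cc(C=O)cc(OC)c1OCc1ccccc1
F2 | step 5 | (2E)-3-[4-(benzyloxy)-3,5-dimethoxyphenyl]-1-(5-bromo-2-hydroxy-3-methoxyphenyl)prop-2-en-1-one | COc1cc(/C=C/C(=O)c2cc(Br)cc(OC)c2O)cc(OC)c1OCc1ccccc1
F3 | step 5 | racemic 2-[4-(benzyloxy)-3,5-dimethoxyphenyl]-6-bromo-8-methoxy-2,3-dihydro-4H-chromen-4-one | COc1cc(C2CC(=O)c3cc(Br)cc(OC)c3O2)cc(OC)c1OCc1ccccc1
F0 | step 9 | none | none
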